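The colleague who charges these flasks has several ways of bringing substrate and coupling partner together and wants to know how much substrate ends as self-condensation product.

| flask | substrate | coupling partner | remark | time |
|---|---|---|---|---|
| Monday's | 12 mM | 5 equiv | run made earlier |  |
| Thursday's | 12 mM | 2.5 equiv | run made earlier |  |
| Sunday's | 12 mM | 10 equiv | run made earlier |  |
| dusk | 12 mM (fed, over 2.5 min) | 5.00 equiv | all else is in the flask from the start; the feed brings no volume worth counting | 4.0 min |
| autumn | 12 mM | 5.00 equiv (fed, over 2.5 min) | all else is in the flask from the start; the feed brings no volume worth counting | 4.0 min |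
| midnight | 12 mM | 5.00 equiv (fed, over 40 s) | all else is in the flask from the start; the feed brings no volume worth counting | 4.0 min |
| spring | 12 mM | 5.00 equiv (in portions, 4, over 2.5 min) | first portion at the start, last at 2.5 min | 4.0 min |
| noon | 12 mM | 5.00 equiv | everything together at the start | 4.0 min |

| run | time / min | self-condensation product / % | target / % | substrate / % |
|---|---|---|---|---|
| Monday's | 0.200 | 19 | 4 | 47 |
| Monday's | 0.333 | 26 | 7 | 38 |
| Monday's | 0.417 | 30 | 5 | 28 |
| Monday's | 0.667 | 31 | 9 | 20 |
| Monday's | 1.00 | 30 | 8 | 10 |
| Monday's | 1.50 | 33 | 8 | 5 |
| Monday's | 2.50 | 34 | 11 | 1 |
| Thursday's | 0.167 | 23 | 0 | 62 |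
| Thursday's | 0.500 | 39 | 1 | 33 |
| Thursday's | 0.833 | 45 | 7 | 22 |
| Thursday's | 1.33 | 49 | 8 | 10 |
| Thursday's | 2.00 | 48 | 7 | 7 |
| Thursday's | 2.50 | 49 | 8 | 3 |
| Thursday's | 3.00 | 50 | 8 | 3 |
| Sunday's | 0.500 | 18 | 12 | 13 |
| Sunday's | 1.00 | 19 | 11 | 5 |
| Sunday's | 1.33 | 16 | 13 | 3 |
| Sunday's | 2.00 | 17 | 11 | 0 |
| Sunday's | 2.50 | 16 | 13 | 1 |
| Sunday's | 3.00 | 18 | 15 | 0 |

(standard deviation of a reading: 1.5 percentage points)

- percentages count the substrate that a species holds: one self-condensation product counts as two

- the flask that comes out highest in amount of self-condensation product, in percent of the substrate charged, or "all alike" when all lie within 1.5 percentage points (dusk / autumn / midnight / spring / noon / all alike)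
- self-condensation product at the end, in percent of the substrate charged, dusk
- self-condensation product at the end, in percent of the substrate charged, autumn
- self-condensation product at the end, in percent of the substrate charged, midnight
- self-condensation product at the end, in percent of the substrate charged, spring
- self-condensation product at the end, in percent of the substrate charged, noon

I work with the fraction left, x, which is c(substrate) over its charge. Self-condensation takes substrate at a times x squared, and the cross route, pseudo-first-order while the partner stands in excess, takes it at b times x. Monday's tail gives a reading of b: between 0.667 min and 1.50 min the substrate falls from 20% to 5%, a fractional rate of 1.66 /min, and that reading still holds some self-condensation. Monday's final 34%, set against the rest at a typical x of 0.5, gives 97.1%, my rough even point, the fraction left at which both routes take substrate equally fast, and so a is 1.71 /min.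

A Monday flask starts with the routes close, 1.71 /min against 1.66 /min. Each factor 2 lost in x then costs the cross route a factor 2 but self-condensation a factor 4, so, with c(coupling partner) held, the self-condensation share at any moment is x over x plus the even point. I let the even point move in proportion to the equivalents, and summing that share down the whole charge gives 45.7% for Thursday's run, read at 50%, and 19.3% for Sunday's, read at 18%. In dusk the feed supplies 0.400 /min of the charge, and I take x to stand where both routes together remove that, at 19.9%, so I commit to 17.0% for dusk, less than Monday's reading.

The forecast says autumn comes highest, in its words “partner arrives late, so dimer wins”, with 16% for dusk, 69% for autumn, 54% for midnight, 61% for spring and 34% for noon; its dusk value lies close to mine.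

The flasks give 15.8% for dusk, 67.4% for autumn, the highest, 51.9% for midnight, 60.1% for spring and 32.6% for noon.

    2 substrate → self-condensation product (k = 1.60 /M/s)
    adduct → decomposed reagent (k = 0.160 /s)
    substrate + coupling partner ⇌ adduct, settled at all times (K = 2.80 /M)
    adduct → target (k = 0.0310 /s)

In dusk, at 2.00 min, substrate stands at 18.1% while the adduct holds 2.72%, and the even point puts the self-condensation share of that moment at 15.7%, while the product accumulated by then is 9.59% of the charge and by the end 15.8%. In midnight, the end of the feed at 0.667 min finds 48.5% as self-condensation product with 23.4% as substrate and 3.71% as adduct, and the share summed over that substrate, added to that product, comes to 50.9%, where the flask gives 51.9%.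

(The data stem from a simulated flask from invented constants; the scatter is artificial.)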